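**Assumption:** the acyl chain is read as n‑octadecanoyl (stearoyl), so the target is the 9‑O‑stearate of (+)‑lariciresinol, (2S,3R,4R), with 2,3‑trans/3,4‑cis substituents on the tetrahydrofuran.

## Retrosynthetic overview

1. 13 ⇒ 11 + 12: last‑step chemoselective acylation of the only aliphatic OH.
2. 11 ⇒ 9: the only ring made in the route (the tetrahydrofuran) is closed by the C7–O9′ bond. A p‑quinone methide is generated at one of the two homotopic benzylic CH2 groups of unprotected, C2‑symmetric secoisolariciresinol and captured by the γ′‑OH, which sets C2.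
3. 9 ⇒ 8: one global hydride reduction removes both auxiliaries and unmasks both phenols.
4. 8 ⇒ 2 × 5: auxiliary‑controlled oxidative 8–8′ dimerisation of two C6C3 units sets both R centres (C3 and C4 of the target) in one step.
5. 5 ⇒ 1 + 2 + 3 (one pot).

## Route

Step 1
Reactants: 1 3‑(4‑hydroxy‑3‑methoxyphenyl)propanoic acid (dihydroferulic acid); 2 pivaloyl chloride; 3 (S)‑4‑isopropyloxazolidin‑2‑one
Product: 5 (S)‑4‑isopropyl‑3‑{3‑[3‑methoxy‑4‑(pivaloyloxy)phenyl]propanoyl}oxazolidin‑2‑one, via mixed pivalic anhydride 4 (not isolated)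
Conditions: Et3N (3.5 equiv), 2 (2.05 equiv), THF, −20 °C → rt, 2 h; then LiCl (1.1 equiv), 3 (1.05 equiv), rt, 12 h
Reagents that add atoms: pivaloyl chloride 2, CC(C)(C)C(=O)Cl; (S)‑4‑isopropyloxazolidin‑2‑one 3, CC(C)[C@H]1COC(=O)N1
Why: Mixed‑anhydride N‑acylation of an oxazolidinone (PivCl/Et3N/LiCl), in which the second equivalent of PivCl caps the phenol as its pivalate while the first activates the acid, and the LiCl‑activated oxazolidinone then attacks the unhindered carbonyl of 4; the only stereocentre is the one bought with the auxiliary.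

Step 2
Reactants: 5 (two molecules)
Product: 8 (2R,3R)‑1,4‑bis[(S)‑4‑isopropyl‑2‑oxooxazolidin‑3‑yl]‑2,3‑bis[3‑methoxy‑4‑(pivaloyloxy)benzyl]butane‑1,4‑dione, via lithium Z‑enolate 6 (not isolated), via trichlorotitanium Z‑enolate 7 (not isolated)
Conditions: LDA (1.1 equiv), THF, −78 °C, 45 min; TiCl4 (1.1 equiv), −78 °C → rt, 12 h; chromatography then recrystallisation to remove the minor R,S dimer
Reagents that add atoms: none
Why: Oxidative enolate homocoupling, in which one‑electron oxidation of the chelated Z‑titanium enolate by Ti(IV) gives α‑carbonyl radicals that dimerise on the face anti to the 4‑isopropyl group, so both new centres are R by the Evans facial model, and this is the open‑chain counterpart of the 8–8′ radical coupling of two phenylpropanoid units.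

Step 3
Reactants: 8
Product: 9 (2R,3R)‑2,3‑bis(4‑hydroxy‑3‑methoxybenzyl)butane‑1,4‑diol (secoisolariciresinol)
Conditions: LiAlH4 (6 equiv), THF, 0 °C → rt, 3 h; aq Rochelle salt, then citric acid to pH 5
Reagents that add atoms: none
Why: Hydride reduction, in which LiAlH4 cleaves both exocyclic imide carbonyls to CH2OH (releasing 3) and reduces both aryl pivalates to free phenols in the same operation, without touching the two non‑epimerisable stereocentres.

Step 4
Reactants: 9
Product: 11 (+)‑lariciresinol, 4‑[(2S,3R,4R)‑4‑(4‑hydroxy‑3‑methoxybenzyl)‑3‑(hydroxymethyl)tetrahydrofuran‑2‑yl]‑2‑methoxyphenol, via p‑quinone methide 10 (not isolated)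
Conditions: DDQ (1.0 equiv, added over 1 h), 1,4‑dioxane, 15–20 °C, 2 h; recovered 9 recycled
Reagents that add atoms: none
Why: Proposed new method: DDQ removes hydride from one of the two homotopic benzylic CH2 groups para to a free phenol to give p‑quinone methide 10, which is captured 5‑exo by the 9′‑OH (intramolecular oxa‑1,6‑addition) with the aryl group settling anti to both existing ring substituents (2,3‑trans, the S centre, also the thermodynamic outcome because the benzylic ether can re‑ionise), which is the same quinone‑methide/γ‑hydroxyl ring closure that builds the furan rings of pinoresinol in the plant; the closest known reaction types are DDQ oxidative cyclisation of dibenzylbutane‑1,4‑diols to 7,9′‑epoxylignans and acid‑mediated cyclisation of 7‑hydroxysecoisolariciresinol to lariciresinol.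

Step 5
Reactants: 11 (+)‑lariciresinol; 12 vinyl stearate (ethenyl octadecanoate)
Product: 13 [(2S,3R,4R)‑4‑(4‑hydroxy‑3‑methoxybenzyl)‑2‑(4‑hydroxy‑3‑methoxyphenyl)tetrahydrofuran‑3‑yl]methyl octadecanoate (target)
Conditions: immobilised Candida antarctica lipase B, 12 (3 equiv), 4 Å MS, 2‑methyl‑2‑butanol, 50 °C, 24–48 h
Reagents that add atoms: vinyl stearate 12, CCCCCCCCCCCCCCCCCC(=O)OC=C
Why: Lipase‑catalysed irreversible transesterification with a vinyl ester, in which the enzyme acylates the single primary aliphatic OH and does not accept phenols, while tautomerisation of the released vinyl alcohol to acetaldehyde drives the reaction, and no stereocentre is touched.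

## Compound list

1 | 3‑(4‑hydroxy‑3‑methoxyphenyl)propanoic acid (dihydroferulic acid) | COc1cc(CCC(=O)O)ccc1O | starting material
2 | pivaloyl chloride | CC(C)(C)C(=O)Cl | starting material
3 | (S)‑4‑isopropyloxazolidin‑2‑one | CC(C)[C@H]1COC(=O)N1 | starting material
4 | 3‑[3‑methoxy‑4‑(pivaloyloxy)phenyl]propanoic pivalic anhydride | COc1cc(CCC(=O)OC(=O)C(C)(C)C)ccc1OC(=O)C(C)(C)C | intermediate
5 | (S)‑4‑isopropyl‑3‑{3‑[3‑methoxy‑4‑(pivaloyloxy)phenyl]propanoyl}oxazolidin‑2‑one | COc1cc(CCC(=O)N2[C@@H](C(C)C)COC2=O)ccc1OC(=O)C(C)(C)C | intermediate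
6 | lithium (Z)‑enolate of 5 | [Li]O/C(=C\Cc1ccc(OC(=O)C(C)(C)C)c(OC)c1)N1[C@@H](C(C)C)COC1=O | intermediate
7 | trichlorotitanium (Z)‑enolate of 5 | Cl[Ti](Cl)(Cl)O/C(=C\Cc1ccc(OC(=O)C(C)(C)C)c(OC)c1)N1[C@@H](C(C)C)COC1=O | intermediate
8 | (2R,3R)‑1,4‑bis[(S)‑4‑isopropyl‑2‑oxooxazolidin‑3‑yl]‑2,3‑bis[3‑methoxy‑4‑(pivaloyloxy)benzyl]butane‑1,4‑dione | O=C(N1[C@@H](C(C)C)COC1=O)[C@H](Cc1ccc(OC(=O)C(C)(C)C)c(OC)c1)[C@@H](Cc1ccc(OC(=O)C(C)(C)C)c(OC)c1)C(=O)N1[C@@H](C(C)C)COC1=O | intermediate
9 | (2R,3R)‑2,3‑bis(4‑hydroxy‑3‑methoxybenzyl)butane‑1,4‑diol (secoisolariciresinol) | OC[C@H](Cc1ccc(O)c(OC)c1)[C@@H](Cc1ccc(O)c(OC)c1)CO | intermediate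
10 | mono‑p‑quinone methide of 9 (exocyclic C7=C1 alkene on one guaiacyl ring turned 2‑methoxycyclohexa‑2,5‑dienone; both sp3 centres as in 9; alkene geometry not defined) | OC[C@H](C=C1C=CC(=O)C(OC)=C1)[C@@H](Cc1ccc(O)c(OC)c1)CO | intermediate
11 | (+)‑lariciresinol, 4‑[(2S,3R,4R)‑4‑(4‑hydroxy‑3‑methoxybenzyl)‑3‑(hydroxymethyl)tetrahydrofuran‑2‑yl]‑2‑methoxyphenol | OC[C@H]1[C@@H](Cc2ccc(O)c(OC)c2)CO[C@@H]1c1ccc(O)c(OC)c1 | intermediate
12 | vinyl stearate (ethenyl octadecanoate) | CCCCCCCCCCCCCCCCCC(=O)OC=C | starting material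
13 | [(2S,3R,4R)‑4‑(4‑hydroxy‑3‑methoxybenzyl)‑2‑(4‑hydroxy‑3‑methoxyphenyl)tetrahydrofuran‑3‑yl]methyl octadecanoate | CCCCCCCCCCCCCCCCCC(=O)OC[C@H]1[C@@H](Cc2ccc(O)c(OC)c2)CO[C@@H]1c1ccc(O)c(OC)c1 | target

## Step count and risks

Total step count: 5. Longest linear sequence: 5 (1 → 5 → 8 → 9 → 11 → 13).

Steps most likely to fail (step 4 is the riskiest):

**Step 2 (oxidative dimerisation).** The risks are a modest diastereomer ratio and yield, and acyl transfer from the aryl pivalate to the enolate. The fallback sets out from 5 and returns at 9, and replaces the dimerisation by a stepwise assembly of the two halves.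
- The sodium enolate of 5 (NaHMDS, THF, −78 °C) is alkylated with tert‑butyl bromoacetate anti to the isopropyl group to give the succinate‑type tert‑butyl ester imide F1.
- LiBH4 (THF, 1 equiv H2O, 0 °C) removes the auxiliary to give the hydroxy tert‑butyl ester F2.
- TFA in CH2Cl2 closes F2 to the (R)‑β‑benzyl‑γ‑butyrolactone F3.
- The lithium enolate of F3 (LDA, THF, −78 °C) adds to commercial 4‑benzyloxy‑3‑methoxybenzaldehyde anti to the β‑substituent to give the trans aldol lactone F4 (mixture at the carbinol carbon).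
- H2, Pd/C with catalytic HClO4 in AcOH–EtOAc removes the benzylic hydroxyl and the benzyl ether to give the (3R,4R)‑matairesinol mono‑pivalate F5.
- LiAlH4 in THF opens the lactone and cleaves the pivalate to give 9.

**Step 4 (mono‑oxidative cyclisation).** The yield is capped statistically near 50 % because the product still carries a second oxidisable benzylic position. Over‑oxidation leads to the furofuran, and acid from the spent quinone can divert the quinone methide to the aryltetralin. The fallback sets out from 9 and returns at 11. Oxidation is run to completion with DDQ (2.2 equiv, dioxane, rt) so that both quinone methides are trapped, the second by the 9‑OH of 11, giving (+)‑pinoresinol F6. One benzylic C–O bond is then hydrogenolysed (H2 1 atm, 10 % Pd/C, EtOAc–MeOH, rt, stopped near 1 equiv uptake) to give 11. Over‑reduced material is 9 itself and re‑enters the sequence.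

**Step 5 (enzymatic acylation).** The primary OH sits on a ring carbon flanked by two substituted carbons and may be accepted slowly by the lipase. The fallback sets out from 11 and returns at 13. All three hydroxyls are acylated with stearoyl chloride (3.5 equiv, pyridine, cat. DMAP, CH2Cl2, rt) to give lariciresinol tristearate F7. The two far more electrophilic aryl esters are then removed by chemoselective aminolysis with pyrrolidine (2.5 equiv, THF, 0 °C → rt), leaving the alkyl stearate 13.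

## Further compounds

F1 | step 2 | tert‑butyl (3R)‑3‑{[(4S)‑4‑isopropyl‑2‑oxooxazolidin‑3‑yl]carbonyl}‑4‑[3‑methoxy‑4‑(pivaloyloxy)phenyl]butanoate | CC(C)(C)OC(=O)C[C@@H](Cc1ccc(OC(=O)C(C)(C)C)c(OC)c1)C(=O)N1[C@@H](C(C)C)COC1=O
F2 | step 2 | tert‑butyl (3R)‑3‑(hydroxymethyl)‑4‑[3‑methoxy‑4‑(pivaloyloxy)phenyl]butanoate | CC(C)(C)OC(=O)C[C@@H](Cc1ccc(OC(=O)C(C)(C)C)c(OC)c1)CO
F3 | step 2 | (R)‑4‑[3‑methoxy‑4‑(pivaloyloxy)benzyl]dihydrofuran‑2(3H)‑one | O=C1C[C@@H](Cc2ccc(OC(=O)C(C)(C)C)c(OC)c2)CO1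
F4 | step 2 | (3S,4R)‑3‑{[4‑(benzyloxy)‑3‑methoxyphenyl](hydroxy)methyl}‑4‑[3‑methoxy‑4‑(pivaloyloxy)benzyl]dihydrofuran‑2(3H)‑one (trans on the ring, carbinol epimers) | O=C1[C@H](C(O)c2ccc(OCc3ccccc3)c(OC)c2)[C@@H](Cc2ccc(OC(=O)C(C)(C)C)c(OC)c2)CO1
F5 | step 2 | (3R,4R)‑3‑(4‑hydroxy‑3‑methoxybenzyl)‑4‑[3‑methoxy‑4‑(pivaloyloxy)benzyl]dihydrofuran‑2(3H)‑one (matairesinol mono‑pivalate) | O=C1[C@H](Cc2ccc(O)c(OC)c2)[C@@H](Cc2ccc(OC(=O)C(C)(C)C)c(OC)c2)CO1
F6 | step 4 | (+)‑pinoresinol (7S,7′S,8R,8′R; cis‑fused 2,6‑diaryl‑3,7‑dioxabicyclo[3.3.0]octane with both aryl groups exo) | C1O[C@H](c2ccc(O)c(OC)c2)[C@H]2CO[C@H](c3ccc(O)c(OC)c3)[C@@H]12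
F7 | step 5 | (+)‑lariciresinol tristearate (9‑O and both phenolic O octadecanoylated) | CCCCCCCCCCCCCCCCCC(=O)OC[C@H]1[C@@H](Cc2ccc(OC(=O)CCCCCCCCCCCCCCCCC)c(OC)c2)CO[C@@H]1c1ccc(OC(=O)CCCCCCCCCCCCCCCCC)c(OC)c1
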